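Numbering: ring A = C1–C5/C10 (gem-dimethyl C4), ring B = C5–C10, C11 = benzylic carbon. Ring B is closed last, across C9–C10, by a ring-contracting Ireland–Claisen rearrangement. It exploits the γ,δ-unsaturated relationship between the methyl carbon on C9 (raised to the carboxyl level) and the C5=C6 double bond of ring B. The precursor is a cis-4,6-disubstituted δ-lactone carrying the ring A cyclohexenyl unit at its carbinol carbon and the arylmethyl group at its α-carbon. One operation forms ring B, quaternary C9, the C10 stereocentre and the C5=C6 alkene through an enforced boat transition state, relays the carbinol configuration to C9/C10 and erases the α-epimer mixture.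

Key step: step 10

Remark: the aryl hydrogen sulfate would be handled as its sodium salt and is written throughout in the free acid form. Abbreviations: Ar = 4,5-bis(benzyloxy)-2-[(triisopropylsilyl)oxy]phenyl; Dec = (1R,2R,8aS)-1,2,5,5-tetramethyl-1,2,3,5,6,7,8,8a-octahydronaphthalen-1-yl; arene carbons C1′–C6′ start at the carbon bearing C11.

Step 1
Reactants: 1 3,4-bis(benzyloxy)phenol
Product: 2 4,5-bis(benzyloxy)-2-hydroxybenzaldehyde
Conditions: MgCl2, Et3N, (CH2O)n, MeCN, 80 °C
Reagents that add atoms: paraformaldehyde (as formaldehyde), C=O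
Why: Magnesium phenoxide-directed ortho-formylation should take place at the ortho position not flanked by a benzyloxy group, a second formaldehyde acting as hydride acceptor.

Step 2
Reactants: 2 4,5-bis(benzyloxy)-2-hydroxybenzaldehyde
Product: 3 4,5-bis(benzyloxy)-2-[(triisopropylsilyl)oxy]benzaldehyde
Conditions: TIPSCl, imidazole, DMAP (cat.), DMF, 25–40 °C
Reagents that add atoms: chlorotriisopropylsilane, CC(C)[Si](Cl)(C(C)C)C(C)C
Why: Standard phenol silylation; the bulky aryl silyl ether is chosen to survive LDA, LiAlH4 and Dess–Martin conditions and to be cleaved under the basic Wolff–Kishner conditions of step 12.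

Step 3
Reactants: 3 4,5-bis(benzyloxy)-2-[(triisopropylsilyl)oxy]benzaldehyde
Product: 4 ArCH2OH, {4,5-bis(benzyloxy)-2-[(triisopropylsilyl)oxy]phenyl}methanol
Conditions: NaBH4, MeOH–THF, 0 °C
Reagents that add atoms: none
Why: Chemoselective borohydride reduction of the aryl aldehyde to the benzylic alcohol.

Step 4
Reactants: 4 ArCH2OH
Product: 5 ArCH2Br, [4,5-bis(benzyloxy)-2-(bromomethyl)phenoxy]triisopropylsilane
Conditions: CBr4, PPh3, CH2Cl2, 0 °C; used without storage
Reagents that add atoms: carbon tetrabromide, BrC(Br)(Br)Br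
Why: Appel bromination converts the electron-rich benzylic alcohol to the bromide under neutral conditions.

Step 5
Reactants: 6 (3R)-5-methoxy-3-methyl-5-oxopentanoic acid (methyl hydrogen (R)-3-methylglutarate)
Product: 7 methyl (3S)-5-chloro-3-methyl-5-oxopentanoate
Conditions: (COCl)2, DMF (cat.), CH2Cl2, 0 → 25 °C
Reagents that add atoms: oxalyl chloride, O=C(Cl)C(=O)Cl
Why: Acid chloride formation through the Vilsmeier-type chloroiminium; the β-stereocentre (future C8) cannot epimerise (the descriptor changes only by priority).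

Step 6
Reactants: 8 2,2-dimethylcyclohexanone
Product: 9 (E)-N′-(2,2-dimethylcyclohexylidene)-2,4,6-triisopropylbenzenesulfonohydrazide
Conditions: 2,4,6-triisopropylbenzenesulfonohydrazide, MeOH, HCl (cat.), 25 °C
Reagents that add atoms: 2,4,6-triisopropylbenzenesulfonohydrazide, CC(C)c1cc(C(C)C)c(S(=O)(=O)NN)c(C(C)C)c1
Why: Hydrazone condensation; the N–N bond settles anti to the quaternary carbon, which sets up syn-deprotonation at the only α-methylene.

Step 7
Reactants: 9 (E)-N′-(2,2-dimethylcyclohexylidene)-2,4,6-triisopropylbenzenesulfonohydrazide; 7 methyl (3S)-5-chloro-3-methyl-5-oxopentanoate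
Product: 12 methyl (3R)-5-(6,6-dimethylcyclohex-1-en-1-yl)-3-methyl-5-oxopentanoate, via vinyllithium 10 (not isolated), via vinylzinc chloride 11 (not isolated)
Conditions: n-BuLi (2.2 equiv), TMEDA, THF, −78 → 0 °C; ZnCl2, THF, −78 → 0 °C; Pd(PPh3)4 (cat.), then 7, 0 → 25 °C
Reagents that add atoms: none
Why: The Shapiro reaction gives the ring A vinyllithium regiospecifically, and transmetalation to zinc followed by Negishi acylation with the acid chloride leaves the methyl ester untouched.

Step 8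
Reactants: 12 methyl (3R)-5-(6,6-dimethylcyclohex-1-en-1-yl)-3-methyl-5-oxopentanoate
Product: 14 (4R,6R)-6-(6,6-dimethylcyclohex-1-en-1-yl)-4-methyloxan-2-one (cis), via hydroxy ester 13 (not isolated)
Conditions: (S)-2-methyl-CBS-oxazaborolidine (cat.), catecholborane, toluene, −78 °C; work-up; PPTS (cat.), toluene, 60 °C
Reagents that add atoms: none
Why: Reagent-controlled Corey–Bakshi–Shibata 1,2-reduction, with the bulky cyclohexenyl group as the large substituent, should set the (R)-carbinol (future C6–O), and acid-catalysed δ-lactonisation gives the cis lactone, from which any trans diastereomer can be separated.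

Step 9
Reactants: 14 (4R,6R)-6-(6,6-dimethylcyclohex-1-en-1-yl)-4-methyloxan-2-one; 5 ArCH2Br
Product: 15 (3S,4R,6R)-3-(ArCH2)-6-(6,6-dimethylcyclohex-1-en-1-yl)-4-methyloxan-2-one (3,4-trans expected; the C3 epimer is equally usable)
Conditions: LDA, THF, −78 °C; then 5, DMPU, −78 → −30 °C
Reagents that add atoms: none
Why: Lactone enolate alkylation with the reactive benzylic bromide should occur anti to the C4 methyl group; the C3 configuration is erased in step 10.

Step 10
Reactants: 15 (3S,4R,6R)-3-(ArCH2)-6-(6,6-dimethylcyclohex-1-en-1-yl)-4-methyloxan-2-one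
Product: 18 [(1S,2R,8aR)-1-(ArCH2)-2,5,5-trimethyl-1,2,3,5,6,7,8,8a-octahydronaphthalen-1-yl]methanol, via silyl ketene acetal 16 (not isolated), via trimethylsilyl ester 17 (not isolated)
Conditions: LDA, TMSCl/Et3N, THF–DMPU, −78 → 25 °C; solvent exchange to toluene, 110 °C; then LiAlH4, THF, 0 → 25 °C
Reagents that add atoms: none
Why: Deprotonation at C3 (the only α-C–H) and O-silylation give the ring-locked silyl ketene acetal 16, which on heating undergoes a concerted suprafacial [3,3]-sigmatropic shift (the C6–O bond breaks, the C9–C10 bond forms) to silyl ester 17, reduced in the same flask; the closest known reaction type is the ring-contracting Ireland–Claisen rearrangement of 6-alkenyl δ-lactone silyl ketene acetals to cyclohex-3-enecarboxylic acids. Ring B closes by this sigmatropic ring contraction (six-membered lactone to six-membered carbocycle), and the C5=C6 double bond arises by allylic transposition of the ring A alkene. Because the lactone oxygen and C8 are tied in one ring, only a boat transition state is possible, so C9 (quaternary) and C10 are fixed by the C6 carbinol centre together with the ring-fixed ketene acetal and ring A alkene geometries: the new bond reaches C10 on the face of the breaking C–O bond, the carboxyl carbon ends anti to H10 and the arylmethyl group syn to H10. The cis relationship of the lactone substituents places the C8 methyl group on the face of H10 and the arylmethyl group, as the target requires. Both C3 epimers of 15 converge on the same ketene acetal, and the selectivities needed (O- over C-silylation, rearrangement over ionisation of the allylic C–O bond) are served by an internal TMSCl quench and a non-polar solvent for the thermal stage.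

Step 11
Reactants: 18 [(1S,2R,8aR)-1-(ArCH2)-2,5,5-trimethyl-1,2,3,5,6,7,8,8a-octahydronaphthalen-1-yl]methanol
Product: 19 (1S,2R,8aR)-1-(ArCH2)-2,5,5-trimethyl-1,2,3,5,6,7,8,8a-octahydronaphthalene-1-carbaldehyde
Conditions: Dess–Martin periodinane, NaHCO3, CH2Cl2, 0 → 25 °C
Reagents that add atoms: none
Why: Dess–Martin oxidation of the neopentyl primary alcohol gives an aldehyde without α-hydrogen, so nothing can epimerise.

Step 12
Reactants: 19 (1S,2R,8aR)-1-(ArCH2)-2,5,5-trimethyl-1,2,3,5,6,7,8,8a-octahydronaphthalene-1-carbaldehyde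
Product: 21 4,5-bis(benzyloxy)-2-(Dec-methyl)phenol, via hydrazone 20 (not isolated)
Conditions: N2H4·H2O, EtOH, 80 °C; concentrate; KOtBu, DMSO, 25 °C; aq. KOH work-up, inert atmosphere
Reagents that add atoms: none
Why: Wolff–Kishner reduction of the preformed hydrazone with KOtBu in DMSO at ambient temperature turns the formyl group into the C9 methyl group without alkene migration, and the basic medium should also cleave the aryl silyl ether while the benzyl ethers are inert.

Step 13
Reactants: 21 4,5-bis(benzyloxy)-2-(Dec-methyl)phenol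
Product: 22 5,6-bis(benzyloxy)-2-hydroxy-3-(Dec-methyl)benzaldehyde
Conditions: MgCl2, Et3N, (CH2O)n, THF, 70 °C
Reagents that add atoms: paraformaldehyde (as formaldehyde), C=O
Why: Magnesium phenoxide-directed ortho-formylation can only reach C3′, the single free position ortho to the phenol, and leaves that phenol free for sulfation.

Step 14
Reactants: 22 5,6-bis(benzyloxy)-2-hydroxy-3-(Dec-methyl)benzaldehyde
Product: 23 3,4-bis(benzyloxy)-2-formyl-6-(Dec-methyl)phenyl hydrogen sulfate
Conditions: SO3·pyridine (excess), pyridine, 50 °C; aq. NaHCO3 work-up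
Reagents that add atoms: sulfur trioxide–pyridine complex, [O-]S(=O)(=O)[n+]1ccccc1
Why: O-Sulfation of the only free hydroxyl group with an SO3–amine complex gives the aryl sulfate monoester, which is stable to base and to hydrogenolysis.

Step 15
Reactants: 23 3,4-bis(benzyloxy)-2-formyl-6-(Dec-methyl)phenyl hydrogen sulfate
Product: 24 2-formyl-3,4-dihydroxy-6-(Dec-methyl)phenyl hydrogen sulfate (CNP0115595.2)
Conditions: H2 (1 atm), Pd/C, EtOAc–MeOH, 25 °C, stopped after two equivalents of H2; H+ ion-exchange resin, 0 °C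
Reagents that add atoms: none
Why: Hydrogenolysis of the two aryl benzyl ethers should be faster than reduction of the doubly ortho-substituted aryl aldehyde, and the C5=C6 alkene, flanked by the quaternary C4 and the hindered C10, should resist hydrogenation.

Compound list
1 | 3,4-bis(benzyloxy)phenol | Oc1ccc(OCc2ccccc2)c(OCc2ccccc2)c1 | starting material
2 | 4,5-bis(benzyloxy)-2-hydroxybenzaldehyde | O=Cc1cc(OCc2ccccc2)c(OCc2ccccc2)cc1O | intermediate
3 | 4,5-bis(benzyloxy)-2-[(triisopropylsilyl)oxy]benzaldehyde | O=Cc1cc(OCc2ccccc2)c(OCc2ccccc2)cc1O[Si](C(C)C)(C(C)C)C(C)C | intermediate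
4 | {4,5-bis(benzyloxy)-2-[(triisopropylsilyl)oxy]phenyl}methanol | OCc1cc(OCc2ccccc2)c(OCc2ccccc2)cc1O[Si](C(C)C)(C(C)C)C(C)C | intermediate
5 | [4,5-bis(benzyloxy)-2-(bromomethyl)phenoxy]triisopropylsilane | BrCc1cc(OCc2ccccc2)c(OCc2ccccc2)cc1O[Si](C(C)C)(C(C)C)C(C)C | intermediate
6 | (3R)-5-methoxy-3-methyl-5-oxopentanoic acid | COC(=O)C[C@H](C)CC(=O)O | starting material
7 | methyl (3S)-5-chloro-3-methyl-5-oxopentanoate | COC(=O)C[C@H](C)CC(=O)Cl | intermediate
8 | 2,2-dimethylcyclohexanone | CC1(C)CCCCC1=O | starting material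
9 | (E)-N′-(2,2-dimethylcyclohexylidene)-2,4,6-triisopropylbenzenesulfonohydrazide | CC1(C)CCCC/C1=N\NS(=O)(=O)c1c(C(C)C)cc(C(C)C)cc1C(C)C | intermediate
10 | (6,6-dimethylcyclohex-1-en-1-yl)lithium | [Li]C1=CCCCC1(C)C | intermediate (not isolated)
11 | chloro(6,6-dimethylcyclohex-1-en-1-yl)zinc | Cl[Zn]C1=CCCCC1(C)C | intermediate (not isolated)
12 | methyl (3R)-5-(6,6-dimethylcyclohex-1-en-1-yl)-3-methyl-5-oxopentanoate | COC(=O)C[C@H](C)CC(=O)C1=CCCCC1(C)C | intermediate
13 | methyl (3R,5R)-5-(6,6-dimethylcyclohex-1-en-1-yl)-5-hydroxy-3-methylpentanoate | COC(=O)C[C@H](C)C[C@@H](O)C1=CCCCC1(C)C | intermediate (not isolated)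
14 | (4R,6R)-6-(6,6-dimethylcyclohex-1-en-1-yl)-4-methyloxan-2-one | O=C1C[C@H](C)C[C@H](C2=CCCCC2(C)C)O1 | intermediate
15 | (3S,4R,6R)-3-{[4,5-bis(benzyloxy)-2-(triisopropylsilyloxy)phenyl]methyl}-6-(6,6-dimethylcyclohex-1-en-1-yl)-4-methyloxan-2-one | O=C1[C@@H](Cc2cc(OCc3ccccc3)c(OCc3ccccc3)cc2O[Si](C(C)C)(C(C)C)C(C)C)[C@H](C)C[C@H](C2=CCCCC2(C)C)O1 | intermediate
16 | (2R,4R)-5-{[4,5-bis(benzyloxy)-2-(triisopropylsilyloxy)phenyl]methyl}-2-(6,6-dimethylcyclohex-1-en-1-yl)-4-methyl-6-(trimethylsilyloxy)-3,4-dihydro-2H-pyran | C[C@@H]1C[C@H](C2=CCCCC2(C)C)OC(O[Si](C)(C)C)=C1Cc1cc(OCc2ccccc2)c(OCc2ccccc2)cc1O[Si](C(C)C)(C(C)C)C(C)C | intermediate (not isolated)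
17 | trimethylsilyl (1S,2R,8aR)-1-{[4,5-bis(benzyloxy)-2-(triisopropylsilyloxy)phenyl]methyl}-2,5,5-trimethyl-1,2,3,5,6,7,8,8a-octahydronaphthalene-1-carboxylate | C[C@@H]1CC=C2[C@@H](CCCC2(C)C)[C@]1(C(=O)O[Si](C)(C)C)Cc1cc(OCc2ccccc2)c(OCc2ccccc2)cc1O[Si](C(C)C)(C(C)C)C(C)C | intermediate (not isolated)
18 | [(1S,2R,8aR)-1-{[4,5-bis(benzyloxy)-2-(triisopropylsilyloxy)phenyl]methyl}-2,5,5-trimethyl-1,2,3,5,6,7,8,8a-octahydronaphthalen-1-yl]methanol | C[C@@H]1CC=C2[C@@H](CCCC2(C)C)[C@]1(CO)Cc1cc(OCc2ccccc2)c(OCc2ccccc2)cc1O[Si](C(C)C)(C(C)C)C(C)C | intermediate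
19 | (1S,2R,8aR)-1-{[4,5-bis(benzyloxy)-2-(triisopropylsilyloxy)phenyl]methyl}-2,5,5-trimethyl-1,2,3,5,6,7,8,8a-octahydronaphthalene-1-carbaldehyde | C[C@@H]1CC=C2[C@@H](CCCC2(C)C)[C@]1(C=O)Cc1cc(OCc2ccccc2)c(OCc2ccccc2)cc1O[Si](C(C)C)(C(C)C)C(C)C | intermediate
20 | hydrazone of aldehyde 19 | C[C@@H]1CC=C2[C@@H](CCCC2(C)C)[C@]1(C=NN)Cc1cc(OCc2ccccc2)c(OCc2ccccc2)cc1O[Si](C(C)C)(C(C)C)C(C)C | intermediate (not isolated)
21 | 4,5-bis(benzyloxy)-2-{[(1R,2R,8aS)-1,2,5,5-tetramethyl-1,2,3,5,6,7,8,8a-octahydronaphthalen-1-yl]methyl}phenol | C[C@@H]1CC=C2[C@@H](CCCC2(C)C)[C@]1(C)Cc1cc(OCc2ccccc2)c(OCc2ccccc2)cc1O | intermediate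
22 | 5,6-bis(benzyloxy)-2-hydroxy-3-{[(1R,2R,8aS)-1,2,5,5-tetramethyl-1,2,3,5,6,7,8,8a-octahydronaphthalen-1-yl]methyl}benzaldehyde | C[C@@H]1CC=C2[C@@H](CCCC2(C)C)[C@]1(C)Cc1cc(OCc2ccccc2)c(OCc2ccccc2)c(C=O)c1O | intermediate
23 | 3,4-bis(benzyloxy)-2-formyl-6-{[(1R,2R,8aS)-1,2,5,5-tetramethyl-1,2,3,5,6,7,8,8a-octahydronaphthalen-1-yl]methyl}phenyl hydrogen sulfate | C[C@@H]1CC=C2[C@@H](CCCC2(C)C)[C@]1(C)Cc1cc(OCc2ccccc2)c(OCc2ccccc2)c(C=O)c1OS(=O)(=O)O | intermediate
24 | 2-formyl-3,4-dihydroxy-6-{[(1R,2R,8aS)-1,2,5,5-tetramethyl-1,2,3,5,6,7,8,8a-octahydronaphthalen-1-yl]methyl}phenyl hydrogen sulfate | C[C@@H]1CC=C2[C@@H](CCCC2(C)C)[C@]1(C)Cc1cc(O)c(O)c(C=O)c1OS(=O)(=O)O | target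

Total step count: 15. Longest linear sequence: 11 steps (steps 1–4 and 9–15, from compound 1).

Steps most likely to fail

Step 10. Enolisation of the hindered C3–H may be incomplete, or the ketene acetal may ionise at the allylic C6–O bond before it rearranges, because its boat transition state presses the OSiMe3 group against the carbon bearing the gem-dimethyl group. The rearrangement would then be run on the neutral cyclic enol ether. From 15, reduction with i-Bu2AlH (CH2Cl2, −78 °C) should give the lactol F1. Dehydration with MsCl/Et3N (CH2Cl2, 0 → 40 °C) should give the dihydropyran F2. Thermolysis (o-dichlorobenzene, 200 °C, sealed tube, trace of i-Pr2NEt) should bring about a thermal Claisen rearrangement of this allyl vinyl ether through the same boat, with hydrogen in place of OSiMe3. This leads directly to aldehyde 19, where the route is rejoined and step 11 is skipped.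

Step 13. Carbon–carbon bond formation at C3′, which is flanked by the phenol and a benzyloxy group, may be too slow, so that diarylmethane formation takes over. The aldehyde would then be introduced by directed ortho-lithiation. From 21, MOMCl/i-Pr2NEt (CH2Cl2) should give the MOM ether F3. Treatment with n-BuLi/TMEDA (THF, −20 °C) and then DMF should lithiate the only position lying between two oxygen substituents and give the MOM-protected aldehyde F4. HCl (cat.) in MeOH–THF should then free the chelated phenol and return 22.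

Step 15. The aryl aldehyde may be over-reduced during hydrogenolysis, or the sulfate lost on the acidic resin. Debenzylation would then be done without hydrogen on a protected sulfate. From 22, Cl3CCH2OSO2Cl/Et3N/DMAP (THF) should give the trichloroethyl sulfate diester F5. BCl3/pentamethylbenzene (CH2Cl2, −78 °C) should remove both benzyl groups and give the catechol diester F6. Zn/HCO2NH4 (MeOH, 25 °C) should unmask the sulfate and return 24.

Further compounds
F1 | step 10 | (3S,4R,6R)-3-{[4,5-bis(benzyloxy)-2-(triisopropylsilyloxy)phenyl]methyl}-6-(6,6-dimethylcyclohex-1-en-1-yl)-4-methyloxan-2-ol (lactol, anomers) | OC1[C@@H](Cc2cc(OCc3ccccc3)c(OCc3ccccc3)cc2O[Si](C(C)C)(C(C)C)C(C)C)[C@H](C)C[C@H](C2=CCCCC2(C)C)O1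
F2 | step 10 | (2R,4R)-5-{[4,5-bis(benzyloxy)-2-(triisopropylsilyloxy)phenyl]methyl}-2-(6,6-dimethylcyclohex-1-en-1-yl)-4-methyl-3,4-dihydro-2H-pyran | C1=C(Cc2cc(OCc3ccccc3)c(OCc3ccccc3)cc2O[Si](C(C)C)(C(C)C)C(C)C)[C@H](C)C[C@H](C2=CCCCC2(C)C)O1
F3 | step 13 | 1,2-bis(benzyloxy)-4-(methoxymethoxy)-5-{[(1R,2R,8aS)-1,2,5,5-tetramethyl-1,2,3,5,6,7,8,8a-octahydronaphthalen-1-yl]methyl}benzene | C[C@@H]1CC=C2[C@@H](CCCC2(C)C)[C@]1(C)Cc1cc(OCc2ccccc2)c(OCc2ccccc2)cc1OCOC
F4 | step 13 | 5,6-bis(benzyloxy)-2-(methoxymethoxy)-3-{[(1R,2R,8aS)-1,2,5,5-tetramethyl-1,2,3,5,6,7,8,8a-octahydronaphthalen-1-yl]methyl}benzaldehyde | C[C@@H]1CC=C2[C@@H](CCCC2(C)C)[C@]1(C)Cc1cc(OCc2ccccc2)c(OCc2ccccc2)c(C=O)c1OCOC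
F5 | step 15 | 3,4-bis(benzyloxy)-2-formyl-6-{[(1R,2R,8aS)-1,2,5,5-tetramethyl-1,2,3,5,6,7,8,8a-octahydronaphthalen-1-yl]methyl}phenyl 2,2,2-trichloroethyl sulfate | C[C@@H]1CC=C2[C@@H](CCCC2(C)C)[C@]1(C)Cc1cc(OCc2ccccc2)c(OCc2ccccc2)c(C=O)c1OS(=O)(=O)OCC(Cl)(Cl)Cl
F6 | step 15 | 2-formyl-3,4-dihydroxy-6-{[(1R,2R,8aS)-1,2,5,5-tetramethyl-1,2,3,5,6,7,8,8a-octahydronaphthalen-1-yl]methyl}phenyl 2,2,2-trichloroethyl sulfate | C[C@@H]1CC=C2[C@@H](CCCC2(C)C)[C@]1(C)Cc1cc(O)c(O)c(C=O)c1OS(=O)(=O)OCC(Cl)(Cl)Cl
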